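**Retrosynthetic overview**
1. Feature: each quinone ring is numbered C1=O (beside C2–OH), C3–CH3, C4=O, C5 (inter-ring carbon), C6–CH2CH2Ph. C3 sits between the enolic C2–OH and C4=O, so it is the nucleophilic α-carbon of a vinylogous carboxylic acid.
2. Disconnection 1 (last step): the C3–CH3 and C3'–CH3 bonds lead back to des-methyl bis(hydroxyquinone) 8, two CH2O and two hydrides (reductive alkylation in two directions).
3. Disconnection 2: both quinone rings come from the resorcinol rings of biphenyltetraol 7 by para-oxidation of the C2/C2' phenols, and 7 comes from tetramethyl ether 6.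
4. Disconnection 3: the C5–C5' bond comes from Ullmann homocoupling of aryl iodide 5. Iodide 5 derives from 3,5-dimethoxybibenzyl 4, made from aldehyde 1 and phosphonate 2 by olefination and hydrogenation.
5. Ring order: no ring is constructed. All four six-membered rings are bought as arenes, and the two inner ones become quinones together in step 6.

Key step: step 7

Assumption: the target SMILES carries no stereodescriptor, so the hindered C5–C5' axis is made as a racemate and no stereocontrol is planned.

**Step 1**
Reactants: 1 3,5-dimethoxybenzaldehyde; 2 diethyl benzylphosphonate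
Product: 3 (E)-3,5-dimethoxystilbene
Conditions: KOtBu (1.2 equiv), THF, 0 °C → rt
Reagents that add atoms: diethyl benzylphosphonate 2, CCOP(=O)(Cc1ccccc1)OCC
Why: Horner–Wadsworth–Emmons olefination of a non-enolisable aromatic aldehyde with a benzyl-stabilised phosphonate anion should give the E-alkene, whose geometry is erased in step 2.

**Step 2**
Reactants: 3 (E)-3,5-dimethoxystilbene
Product: 4 3,5-dimethoxybibenzyl [1,3-dimethoxy-5-(2-phenylethyl)benzene]
Conditions: H2 (1 atm), 10 % Pd/C, EtOAc, rt
Reagents that add atoms: none
Why: Heterogeneous catalytic hydrogenation saturates the stilbene C=C at atmospheric pressure and leaves the aryl methyl ethers and both arenes untouched.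

**Step 3**
Reactants: 4 3,5-dimethoxybibenzyl
Product: 5 2-iodo-1,5-dimethoxy-3-(2-phenylethyl)benzene (iodine between the side chain and one OMe)
Conditions: NIS (1.0 equiv), TFA (cat.), MeCN, 0 °C → rt, dark
Reagents that add atoms: N-iodosuccinimide, O=C1CCC(=O)N1I
Why: Electrophilic aromatic iodination goes to the carbon para to one OMe and ortho to the other rather than to the crowded carbon between both OMe groups, the unactivated phenyl ring does not compete, and the iodide is chosen because an electron-rich aryl bromide would be too sluggish in step 4.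

**Step 4**
Reactants: 5 2-iodo-1,5-dimethoxy-3-(2-phenylethyl)benzene (two molecules)
Product: 6 2,2',4,4'-tetramethoxy-6,6'-bis(2-phenylethyl)-1,1'-biphenyl (racemic axis)
Conditions: Cu powder (freshly activated, 8 equiv), neat, 220 °C, Ar
Reagents that add atoms: none
Why: Classical Ullmann reductive homocoupling tolerates two ortho substituents on electron-rich aryl iodides when run hot with excess zerovalent copper, and nothing in 5 other than the carbon–iodine bond reacts at this temperature.

**Step 5**
Reactants: 6 2,2',4,4'-tetramethoxy-6,6'-bis(2-phenylethyl)-1,1'-biphenyl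
Product: 7 6,6'-bis(2-phenylethyl)-1,1'-biphenyl-2,2',4,4'-tetraol
Conditions: BBr3 (6 equiv), CH2Cl2, −78 °C → rt; then H2O, 0 °C
Reagents that add atoms: none
Why: In this Lewis-acid ether cleavage BBr3 binds each methoxy oxygen, bromide removes the methyl group by SN2, and the aqueous quench frees the four phenols without touching the bibenzyl chains.

**Step 6**
Reactants: 7 6,6'-bis(2-phenylethyl)-1,1'-biphenyl-2,2',4,4'-tetraol
Product: 8 5,5'-bi[2-hydroxy-6-(2-phenylethyl)-1,4-benzoquinone] (C3–H and C3'–H free)
Conditions: (KSO3)2NO (5 equiv), aq. KH2PO4 buffer (pH 6)/acetone, 0 °C → rt; then 1 M HCl, EtOAc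
Reagents that add atoms: potassium nitrosodisulfonate (KSO3)2NO, [K+].[K+].[O]N(S(=O)(=O)[O-])S(=O)(=O)[O-]
Why: In this Teuber oxidation one radical takes the hydrogen of the phenol next to the axis, a second binds through oxygen at its free para CH (the carbon between chain and the other OH) and loss of HN(SO3K)2 gives the p-quinone, while the para position of the other OH is blocked by the biaryl bond and C5/C6 of the product are fully substituted, which leaves no site for dibenzofuran closure or self-addition.

**Step 7**
Reactants: 8 5,5'-bi[2-hydroxy-6-(2-phenylethyl)-1,4-benzoquinone]; 9 formaldehyde (37 % aqueous solution); 10 Hantzsch ester (diethyl 2,6-dimethyl-1,4-dihydropyridine-3,5-dicarboxylate)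
Product: 14 5,5'-bi[2-hydroxy-3-methyl-6-(2-phenylethyl)-1,4-benzoquinone], via first quinone methide 11 (not isolated), via monomethyl bisquinone 12 (not isolated), via second quinone methide 13 (not isolated)
Conditions: L-proline (20 mol %), 10 (2.6 equiv), 9 (5 equiv), CH2Cl2/EtOH (1:1), 25 °C, solution of 8 added over 4 h; then 1 M HCl, open to air
Reagents that add atoms: formaldehyde 9, C=O
Why: This is the organocatalytic three-component reductive alkylation (Knoevenagel-type condensation followed by transfer hydrogenation), a reaction type known for 2-hydroxy-1,4-quinones and cyclic 1,3-dicarbonyl compounds with aldehydes, formaldehyde among them. L-Proline activates 9 in its iminium form, the enolic C3 of one ring adds to it and expulsion of proline leaves the 3-methylidene-1,2,4-trione 11, whose exocyclic CH2 accepts hydride from C4 of 10 to restore the hydroxyquinone as 12, and the same cycle on the other ring leads through 13 to 14. No ring is closed and no stereocentre is created, the step only forms the two C3–CH3 bonds. Site selectivity lies in the substrate: C3–H is the only C–H on each quinone ring, C5 and C6 carry carbon substituents so that no open Michael position is left, and C3 and C3' point away from the axis so that a single CH2 cannot span them. What has to be secured is hydride capture of 11 and 13 ahead of conjugate addition of a further hydroxyquinone enol, and this is served by feeding 8 slowly into an excess of 9 and 10 (free enol stays scarce, an excess of 9 is harmless once C3 is blocked) and by the reversibility of that Michael addition under amine catalysis. Rings that 10 may reduce to the benzene-1,2,4-triol level are re-oxidised by air in the acidic work-up.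

**Compound list**
1 | 3,5-dimethoxybenzaldehyde | COc1cc(C=O)cc(OC)c1 | starting material
2 | diethyl benzylphosphonate | CCOP(=O)(Cc1ccccc1)OCC | starting material
3 | (E)-3,5-dimethoxystilbene | COc1cc(/C=C/c2ccccc2)cc(OC)c1 | intermediate
4 | 3,5-dimethoxybibenzyl | COc1cc(CCc2ccccc2)cc(OC)c1 | intermediate
5 | 2-iodo-1,5-dimethoxy-3-(2-phenylethyl)benzene | Ic1c(OC)cc(OC)cc1CCc1ccccc1 | intermediate
6 | 2,2',4,4'-tetramethoxy-6,6'-bis(2-phenylethyl)-1,1'-biphenyl | COc1cc(OC)c(-c2c(OC)cc(OC)cc2CCc2ccccc2)c(CCc2ccccc2)c1 | intermediate
7 | 6,6'-bis(2-phenylethyl)-1,1'-biphenyl-2,2',4,4'-tetraol | Oc1cc(O)c(-c2c(O)cc(O)cc2CCc2ccccc2)c(CCc2ccccc2)c1 | intermediate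
8 | 5,5'-bi[2-hydroxy-6-(2-phenylethyl)-1,4-benzoquinone] | O=C1C=C(O)C(=O)C(CCc2ccccc2)=C1C1=C(CCc2ccccc2)C(=O)C(O)=CC1=O | intermediate
9 | formaldehyde | C=O | starting material
10 | Hantzsch ester, diethyl 2,6-dimethyl-1,4-dihydropyridine-3,5-dicarboxylate | CCOC(=O)C1=C(C)NC(C)=C(C1)C(=O)OCC | starting material
11 | first quinone methide (one ring 3-methylidenecyclohex-5-ene-1,2,4-trione, other ring unchanged hydroxyquinone) | C=C1C(=O)C(=O)C(CCc2ccccc2)=C(C2=C(CCc3ccccc3)C(=O)C(O)=CC2=O)C1=O | intermediate
12 | monomethyl bisquinone (C3–CH3 on one ring, C3'–H on the other) | CC1=C(O)C(=O)C(CCc2ccccc2)=C(C2=C(CCc3ccccc3)C(=O)C(O)=CC2=O)C1=O | intermediate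
13 | second quinone methide (methylated hydroxyquinone ring joined to a 3-methylidene-1,2,4-trione ring) | CC1=C(O)C(=O)C(CCc2ccccc2)=C(C2=C(CCc3ccccc3)C(=O)C(=O)C(=C)C2=O)C1=O | intermediate
14 | 5,5'-bi[2-hydroxy-3-methyl-6-(2-phenylethyl)-1,4-benzoquinone], CNP0136737.0 | CC1=C(O)C(=O)C(CCc2ccccc2)=C(C2=C(CCc3ccccc3)C(=O)C(O)=C(C)C2=O)C1=O | target

**Total step count:** 7
**Longest linear sequence:** 7 steps (1 → 14)

**Steps most likely to fail**

1. **Step 7.**
   - Risk: conjugate addition of still unreacted hydroxyquinone enol to the quinone methides would build methylene-bridged oligomers. Hydride transfer from 10 to the quinone rings would starve the cascade of reductant.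
   - Fallback (methyl groups placed before the rings are oxidised): it sets out from 6 and comes back at 14. Twofold directed ortho-lithiation of 6 at the CH between the two OMe groups of each ring (n-BuLi/TMEDA, THF, 0 °C), quenched with MeI, should give 2,2',4,4'-tetramethoxy-3,3'-dimethyl-6,6'-bis(2-phenylethyl)biphenyl F1. BBr3 in CH2Cl2 then frees 3,3'-dimethyl-6,6'-bis(2-phenylethyl)biphenyl-2,2',4,4'-tetraol F2. Teuber oxidation with (KSO3)2NO as in step 6 attacks the only free ring CH and leads directly to 14.

2. **Step 6.**
   - Risk: radical C–C or C–O coupling and over-oxidation of the free, very electron-rich resorcinol rings, attack at the CH between the two OH groups, and slow transfer of the lipophilic tetraol to the aqueous oxidant.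
   - Fallback (oxygen brought in ionically, quinone made by oxidative demethylation): it sets out from 6 and comes back at 8.
     - NBS (2.1 equiv, MeCN, 0 °C) should brominate para to OMe to give 3,3'-dibromo-4,4',6,6'-tetramethoxy-2,2'-bis(2-phenylethyl)biphenyl F3.
     - Bromine–lithium exchange (n-BuLi, THF, −78 °C) and B(OMe)3 give the bis(dimethyl boronate) F4, which is not isolated.
     - H2O2/NaOH oxidises it to 4,4',6,6'-tetramethoxy-2,2'-bis(2-phenylethyl)biphenyl-3,3'-diol F5.
     - (NH4)2Ce(NO3)6 in MeCN/H2O at 0 °C turns each p-methoxyphenol unit into the quinone, giving 5,5'-bi[2-methoxy-6-(2-phenylethyl)-1,4-benzoquinone] F6.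
     - Saponification of the two vinylogous esters (aq. NaOH/MeOH, then HCl) delivers 8.

3. **Step 4.**
   - Risk: hydrodeiodination at high temperature, and stalling of the coupling because both partners carry two ortho substituents on an electron-rich ring.
   - Fallback (cross-coupling of two differently activated halves under zerovalent palladium catalysis): it sets out from 5 and comes back at 6. Half of 5 is converted by iodine–lithium exchange (n-BuLi, THF, −78 °C) and 2-isopropoxy-4,4,5,5-tetramethyl-1,3,2-dioxaborolane into 2-[2,4-dimethoxy-6-(2-phenylethyl)phenyl]-4,4,5,5-tetramethyl-1,3,2-dioxaborolane F7. Suzuki–Miyaura coupling of this boronate with the other half of 5 (Pd(OAc)2/SPhos, K3PO4, toluene/H2O, 100 °C) should give 6.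

**Further compounds**
F1 | step 7 | 2,2',4,4'-tetramethoxy-3,3'-dimethyl-6,6'-bis(2-phenylethyl)biphenyl | COc1cc(CCc2ccccc2)c(-c2c(CCc3ccccc3)cc(OC)c(C)c2OC)c(OC)c1C
F2 | step 7 | 3,3'-dimethyl-6,6'-bis(2-phenylethyl)biphenyl-2,2',4,4'-tetraol | Cc1c(O)cc(CCc2ccccc2)c(-c2c(CCc3ccccc3)cc(O)c(C)c2O)c1O
F3 | step 6 | 3,3'-dibromo-4,4',6,6'-tetramethoxy-2,2'-bis(2-phenylethyl)biphenyl | COc1cc(OC)c(-c2c(OC)cc(OC)c(Br)c2CCc2ccccc2)c(CCc2ccccc2)c1Br
F4 | step 6 | tetramethyl [4,4',6,6'-tetramethoxy-2,2'-bis(2-phenylethyl)biphenyl-3,3'-diyl]diboronate | COB(OC)c1c(OC)cc(OC)c(-c2c(OC)cc(OC)c(B(OC)OC)c2CCc2ccccc2)c1CCc1ccccc1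
F5 | step 6 | 4,4',6,6'-tetramethoxy-2,2'-bis(2-phenylethyl)biphenyl-3,3'-diol | COc1cc(OC)c(-c2c(OC)cc(OC)c(O)c2CCc2ccccc2)c(CCc2ccccc2)c1O
F6 | step 6 | 5,5'-bi[2-methoxy-6-(2-phenylethyl)-1,4-benzoquinone] | COC1=CC(=O)C(C2=C(CCc3ccccc3)C(=O)C(OC)=CC2=O)=C(CCc2ccccc2)C1=O
F7 | step 4 | 2-[2,4-dimethoxy-6-(2-phenylethyl)phenyl]-4,4,5,5-tetramethyl-1,3,2-dioxaborolane | COc1cc(OC)c(B2OC(C)(C)C(C)(C)O2)c(CCc2ccccc2)c1
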